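**Retrosynthetic overview**
- Last disconnection: the bond between the exocyclic CH2 on chroman C7 and maleimide C3. It is made by an iron-LMCT photoelectrochemical decarboxylative C–H benzylation. This step joins the unprotected (S)-chromanol acetic acid to 3-(4-hydroxyphenyl)maleimide and gives the target directly, with CO2 and H2 as the only other products.
- Enabling feature: the maleimide C3=C4 bond lies between the two imide carbonyls C2 and C5, so a nucleophilic benzylic radical adds at the unsubstituted C3. The para-hydroxyphenyl ring on C4 lets the adduct radical lose H+/e− as a para-quinone methide, whose C3–H tautomerises back to phenol plus C3=C4. The CH2 is benzylic to the chroman arene, so its homologous acetic acid serves as a traceless radical precursor.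
- Chromanol acid: the C3 carbinol comes from Jacobsen–Katsuki epoxidation of a 2,2-dimethylchromene, followed by hydrogenolysis of the benzylic C4–O bond. The chromene comes from methyl 3-hydroxyphenylacetate and prenal by ortho-quinone methide formation and oxa-6π closure.
- Arylmaleimide: Mizoroki–Heck arylation of maleimide with 4-iodophenol.
- Ring order: both benzene rings and the imide ring are bought. The pyran ring is the only lasting ring formed (step 1). A temporary oxirane is formed in step 2 and opened in step 3.

Key step: step 6

Remark on the chemistry: the carbinol carbon (chroman C3) is read from the SMILES as (S), and the CH2 link sits on chroman C7 (para to C4a, meta to O1). Maleimide atoms are numbered N1, C2(=O), C3 (CH2-bearing), C4 (aryl-bearing), C5(=O), and this numbering is also used for the arylmaleimide precursor.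

**Step 1**
Reactants: 1 methyl 2-(3-hydroxyphenyl)acetate; 2 3-methylbut-2-enal (prenal)
Product: 5 methyl 2-(2,2-dimethyl-2H-chromen-7-yl)acetate, via benzodioxaborin 3 (not isolated), via ortho-quinone methide 4 (not isolated)
Conditions: PhB(OH)2 (1 equiv), EtCO2H (cat.), toluene, reflux, Dean–Stark
Reagents that add atoms: none
Why: Boronic-acid-templated ortho-hydroxyalkylation of the phenol at its less hindered ortho position (para to the acetate side chain) should give 3, which fragments on heating to 4 and closes by oxa-6π electrocyclisation (chromene annulation of phenols with enals), with no stereocentre formed.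

**Step 2**
Reactants: 5 methyl 2-(2,2-dimethyl-2H-chromen-7-yl)acetate
Product: 6 methyl 2-[(1aS,7bS)-2,2-dimethyl-1a,7b-dihydro-2H-oxireno[2,3-c]chromen-5-yl]acetate (the (3S,4S)-3,4-epoxychroman)
Conditions: (S,S)-Jacobsen Mn(salen)Cl (cat.), 4-phenylpyridine N-oxide (cat.), aq. NaOCl (pH 11.3), CH2Cl2, 0 °C
Reagents that add atoms: sodium hypochlorite, [Na+].[O-]Cl
Why: In this Jacobsen–Katsuki epoxidation, for which 2,2-dimethylchromenes are the benchmark substrate class, the (S,S)-salen oxo-manganese species should deliver oxygen to one face of the cis C3=C4 bond and set (3S,4S), while ester and arene are inert to buffered bleach at 0 °C.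

**Step 3**
Reactants: 6 the (3S,4S)-epoxychroman ester
Product: 7 methyl 2-[(3S)-3-hydroxy-2,2-dimethyl-3,4-dihydro-2H-chromen-7-yl]acetate
Conditions: H2 (1 atm), 10% Pd/C, EtOAc, rt
Reagents that add atoms: none
Why: Catalytic hydrogenolysis of a benzylic epoxide cleaves only the benzylic C4–O bond, so the C3–O bond keeps its (S) configuration, the C4 stereocentre disappears, and the ester and the aryl alkyl ether remain untouched in the neutral aprotic solvent.

**Step 4**
Reactants: 7 methyl 2-[(3S)-3-hydroxy-2,2-dimethyl-3,4-dihydro-2H-chromen-7-yl]acetate
Product: 9 2-[(3S)-3-hydroxy-2,2-dimethyl-3,4-dihydro-2H-chromen-7-yl]acetic acid, via lithium carboxylate 8 (not isolated)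
Conditions: LiOH, THF–H2O, rt; then 1 M HCl
Reagents that add atoms: lithium hydroxide, [Li+].[OH-]
Why: Ordinary saponification of a methyl ester should proceed cleanly because the carbinol centre has no pathway for epimerisation under these conditions and the chroman ether is stable to base and to brief mild acid.

**Step 5**
Reactants: 10 maleimide (1H-pyrrole-2,5-dione); 11 4-iodophenol
Product: 12 3-(4-hydroxyphenyl)-1H-pyrrole-2,5-dione
Conditions: Pd(OAc)2 (cat.), KOAc, ethylene carbonate, 70 °C, 10 in excess
Reagents that add atoms: none
Why: In this Mizoroki–Heck arylation of maleimide, the weak acetate base should avoid imide ring opening and oligomerisation, epimerisation through the palladium enolate allows the β-hydride elimination that restores the C=C bond, and the excess of 10 suppresses a second arylation.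

**Step 6**
Reactants: 9 2-[(3S)-3-hydroxy-2,2-dimethyl-3,4-dihydro-2H-chromen-7-yl]acetic acid; 12 3-(4-hydroxyphenyl)-1H-pyrrole-2,5-dione
Product: 14 asperimide C, via quinone methide tautomer 13 (not isolated)
Conditions: Fe(OTf)2 (10 mol %), picolinic acid (20 mol %), 2,4,6-collidine (30 mol %), nBu4NPF6, MeCN, 456 nm LEDs, RVC(+) held at the Fe(II)/Fe(III) wave | Nafion | Pt(−) in AcOH–MeCN, N2, rt; 12 (2 equiv)
Reagents that add atoms: none
Why: Proposed new method: the carboxylate of 9 binds Fe(III), and visible-light ligand-to-metal charge transfer followed by loss of CO2 releases the chroman-7-ylmethyl radical in the bulk solution, far from the anode, so that Hofer–Moest over-oxidation to the benzylic cation (and O- or N-benzylation of 12) is avoided. This nucleophilic radical adds to the unsubstituted C3 of 12, the only sterically open terminus of the doubly carbonyl-activated C3=C4 bond, and gives the C4 radical that is stabilised by C5=O and by the para-hydroxyphenyl ring. Because that radical can give up its phenolic hydrogen together with one electron, the weak oxidant Fe(III) carboxylate should convert it by proton-coupled electron transfer into quinone methide 13, whose acidic C3–H is relayed to oxygen by collidine to restore the phenol and the C3=C4 bond of 14, whereas an ordinary phenol, the chroman arene and the secondary alcohol should not be oxidised at this potential. The anode only returns Fe(II) to Fe(III) (two electrons per turnover), and the protons cross the membrane and leave as H2 at the cathode, from which the divided cell keeps the reducible maleimides away. The closest known reaction types are the silver/persulfate decarboxylative benzylation of 2-methyl-1,4-naphthoquinone with arylacetic acids (Kochi–Anderson type), the photocatalytic decarboxylative Giese benzylation of maleimides and the photoelectrochemical LMCT decarboxylative Minisci alkylation, and what is new is the oxidative, C=C-restoring termination on a 3-arylmaleimide. No ring is closed and no lasting stereocentre is formed (C3 of 13 is transient, chroman C3 is remote and untouched), and the selectivities needed, C3 over C4 addition and mono-alkylation, are secured by the C4 aryl group and by the tetrasubstituted product no longer accepting the radical.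

**Compound list**
1 | methyl 2-(3-hydroxyphenyl)acetate | COC(=O)Cc1cccc(O)c1 | starting material
2 | 3-methylbut-2-enal (prenal) | CC(C)=CC=O | starting material
3 | methyl 2-[4-(2-methylprop-1-en-1-yl)-2-phenyl-4H-1,3,2-benzodioxaborinin-7-yl]acetate (racemic at C4, not isolated) | COC(=O)Cc1ccc2C(C=C(C)C)OB(c3ccccc3)Oc2c1 | intermediate
4 | methyl 2-[4-(3-methylbut-2-en-1-ylidene)-3-oxocyclohexa-1,5-dien-1-yl]acetate (ortho-quinone methide, not isolated) | COC(=O)CC1=CC(=O)C(=CC=C(C)C)C=C1 | intermediate
5 | methyl 2-(2,2-dimethyl-2H-chromen-7-yl)acetate | COC(=O)Cc1ccc2C=CC(C)(C)Oc2c1 | intermediate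
6 | methyl 2-[(1aS,7bS)-2,2-dimethyl-1a,7b-dihydro-2H-oxireno[2,3-c]chromen-5-yl]acetate | COC(=O)Cc1ccc2[C@@H]3O[C@@H]3C(C)(C)Oc2c1 | intermediate
7 | methyl 2-[(3S)-3-hydroxy-2,2-dimethyl-3,4-dihydro-2H-chromen-7-yl]acetate | CC1(C)Oc2cc(CC(=O)OC)ccc2C[C@@H]1O | intermediate
8 | lithium 2-[(3S)-3-hydroxy-2,2-dimethyl-3,4-dihydro-2H-chromen-7-yl]acetate (not isolated) | CC1(C)Oc2cc(CC(=O)[O-])ccc2C[C@@H]1O.[Li+] | intermediate
9 | 2-[(3S)-3-hydroxy-2,2-dimethyl-3,4-dihydro-2H-chromen-7-yl]acetic acid | CC1(C)Oc2cc(CC(=O)O)ccc2C[C@@H]1O | intermediate
10 | maleimide (1H-pyrrole-2,5-dione) | O=C1C=CC(=O)N1 | starting material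
11 | 4-iodophenol | Oc1ccc(I)cc1 | starting material
12 | 3-(4-hydroxyphenyl)-1H-pyrrole-2,5-dione | O=C1NC(=O)C(c2ccc(O)cc2)=C1 | intermediate
13 | 3-{[(3S)-3-hydroxy-2,2-dimethyl-3,4-dihydro-2H-chromen-7-yl]methyl}-4-(4-oxocyclohexa-2,5-dien-1-ylidene)pyrrolidine-2,5-dione (imide C3 unspecified, not isolated) | CC1(C)Oc2cc(CC3C(=O)NC(=O)C3=C4C=CC(=O)C=C4)ccc2C[C@@H]1O | intermediate
14 | asperimide C, 3-{[(3S)-3-hydroxy-2,2-dimethyl-3,4-dihydro-2H-chromen-7-yl]methyl}-4-(4-hydroxyphenyl)-1H-pyrrole-2,5-dione | CC1(C)Oc2cc(CC3=C(c4ccc(O)cc4)C(=O)NC3=O)ccc2C[C@@H]1O | target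

**Step count**
Total step count: 6
Longest linear sequence: 5 (steps 1, 2, 3, 4, 6)

**Steps most likely to fail**

**Step 6.** Several processes could undermine the coupling:
- Light absorption by the yellow arylmaleimide may starve the Fe(III) carboxylate of photons.
- The benzylic radical may dimerise, or be over-oxidised and then benzylate oxygen or nitrogen.
- The adduct radical may be reduced instead of oxidised.
- Hydrogen abstraction at the new doubly activated CH2 may erode the product.

The fallback replaces the radical coupling by a polar olefination of known type. It sets out from 9 and 12 and comes back at 14. Copper-catalysed aerobic oxidative decarboxylation of 9 (Cu(OAc)2 cat., O2, DMSO, heat) should give (3S)-3-hydroxy-2,2-dimethyl-3,4-dihydro-2H-chromene-7-carbaldehyde F1. Triphenylphosphine adds to C3 of 12 and, after proton shift, gives the stabilised ylide 3-(4-hydroxyphenyl)-4-(triphenylphosphoranylidene)pyrrolidine-2,5-dione F2. In refluxing THF this ylide undergoes Wittig olefination with F1 to (E)-3-{[(3S)-3-hydroxy-2,2-dimethyl-3,4-dihydro-2H-chromen-7-yl]methylidene}-4-(4-hydroxyphenyl)pyrrolidine-2,5-dione F3. Triethylamine then moves the double bond into the ring by a 1,3-prototropic shift, driven by conjugation with the aryl group and both carbonyls, and gives 14.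

**Step 5.** Base-induced oligomerisation or ring opening of maleimide, a second arylation, or catalyst deactivation by the phenol may spoil the Heck reaction. The fallback changes from palladium catalysis to copper-mediated aryl-radical addition (Meerwein arylation). It sets out from 10 and comes back at 12. Commercial 4-aminophenol is diazotised (NaNO2, aq. HCl, 0 °C) to 4-hydroxybenzenediazonium chloride F4. This salt is added to 10 with CuCl2 (cat.) in aqueous acetone to give 3-chloro-4-(4-hydroxyphenyl)pyrrolidine-2,5-dione F5. Dehydrochlorination with 2,6-lutidine gives 12.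

**Step 1.** The phenol is only weakly activated, so ortho-hydroxyalkylation may be sluggish. Attack at the hindered ortho position or self-condensation of prenal may also compete. The fallback builds the same ortho-quinone methide in stages. It sets out from 1 and comes back at 5 (through 4). Magnesium-mediated ortho-formylation (MgCl2, Et3N, paraformaldehyde, MeCN, reflux; Casnati–Skattebøl type) at the open ortho position should give methyl 2-(4-formyl-3-hydroxyphenyl)acetate F6. Addition of 2-methylprop-1-enylmagnesium bromide (THF, −78 °C) to the chelated aldehyde gives methyl 2-[3-hydroxy-4-(1-hydroxy-3-methylbut-2-en-1-yl)phenyl]acetate F7. Warming F7 in toluene with a trace of PPTS dehydrates it to 4, which closes to 5.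

**Further compounds**
F1 | step 6 | (3S)-3-hydroxy-2,2-dimethyl-3,4-dihydro-2H-chromene-7-carbaldehyde | CC1(C)Oc2cc(C=O)ccc2C[C@@H]1O
F2 | step 6 | 3-(4-hydroxyphenyl)-4-(triphenylphosphoranylidene)pyrrolidine-2,5-dione | O=C1NC(=O)C(=P(c2ccccc2)(c2ccccc2)c2ccccc2)C1c1ccc(O)cc1
F3 | step 6 | (E)-3-{[(3S)-3-hydroxy-2,2-dimethyl-3,4-dihydro-2H-chromen-7-yl]methylidene}-4-(4-hydroxyphenyl)pyrrolidine-2,5-dione | CC1(C)Oc2cc(/C=C3/C(=O)NC(=O)C3c4ccc(O)cc4)ccc2C[C@@H]1O
F4 | step 5 | 4-hydroxybenzenediazonium chloride | Oc1ccc([N+]#N)cc1.[Cl-]
F5 | step 5 | 3-chloro-4-(4-hydroxyphenyl)pyrrolidine-2,5-dione | O=C1NC(=O)C(Cl)C1c1ccc(O)cc1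
F6 | step 1 | methyl 2-(4-formyl-3-hydroxyphenyl)acetate | COC(=O)Cc1ccc(C=O)c(O)c1
F7 | step 1 | methyl 2-[3-hydroxy-4-(1-hydroxy-3-methylbut-2-en-1-yl)phenyl]acetate | COC(=O)Cc1ccc(C(O)C=C(C)C)c(O)c1
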